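The target is a single unbranched, stereocentre-free C1–C20 acyl chain attached to a benzyl ester whose benzene ring is the only ring and a spectator. The route rests on cutting the chain at its midpoint, the C10–C11 bond, which lies far from the ester at C1. In one operation, cross-metathesis joins benzyl undec-10-enoate and undec-1-ene with loss of ethene, creating C10=C11 and with it the complete C20 skeleton. The precursor is simply the benzyl ester of a terminal C11 alkenoic acid, one esterification from commercial materials. A hydrogenation that spares the benzylic C–O bond then removes the alkene and its geometry.

Key step: step 2

Remark on the chemistry: the metathesis product 5 is drawn as its E isomer. The Z isomer expected alongside it is carried through unseparated, because step 3 erases the double bond.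

Step 1
Reactants: 1 undec-10-enoic acid; 2 benzyl alcohol
Product: 3 benzyl undec-10-enoate
Conditions: TsOH·H2O (5 mol%), toluene, reflux, Dean–Stark trap; aqueous NaHCO3 wash, short SiO2 column
Reagents that add atoms: none
Why: Fischer esterification, an acid-catalysed acyl substitution driven to completion by azeotropic removal of water, under which the isolated terminal alkene is inert and no stereocentre is involved.

Step 2
Reactants: 3 benzyl undec-10-enoate; 4 undec-1-ene (3 equiv)
Product: 5 benzyl (E)-icos-10-enoate (with the Z isomer as a minor companion)
Conditions: RuCl2(=CHPh)(H2IMes)(PCy3) (second-generation Grubbs catalyst, 2 mol%), 1,4-benzoquinone (10 mol%), CH2Cl2, 40 °C, slow Ar purge; then ethyl vinyl ether, SiO2 chromatography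
Reagents that add atoms: none
Why: Olefin cross-metathesis by the Chauvin mechanism: the ruthenium benzylidene exchanges onto either terminal olefin through [2+2] cycloaddition and cycloreversion via ruthenacyclobutanes, and the resulting alkylidene captures the other partner to form the C10=C11 bond while ethene leaves the refluxing solution and drives the equilibrium. The closest known reaction type is cross-metathesis of two unhindered monosubstituted olefins bearing only remote, non-coordinating functionality, for which this catalyst is well established; the ester at C1 is nine carbons from the reacting alkene and the benzyl group is inert. No ring closes and no stereocentre forms; the alkene geometry, expected to favour E under equilibrating secondary metathesis, is irrelevant because step 3 removes it. The selectivity required is cross-coupling over homodimerisation, which is purely statistical for two such similar olefins and is secured by the excess of the cheap hydrocarbon 4, so that most of 3 should end up paired with 4. The by-products should separate by polarity on silica gel: icos-10-ene carries no ester and elutes with hexanes, whereas the diester homodimer of 3 carries two and is retained longer than 5. 1,4-Benzoquinone is added to intercept ruthenium hydrides, since double-bond migration before metathesis would give chain-length homologues that could not be removed later.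

Step 3
Reactants: 5 benzyl (E)-icos-10-enoate (with its Z isomer)
Product: 6 benzyl icosanoate (eicosanoic acid phenylmethyl ester)
Conditions: H2 (1–3 atm), RhCl(PPh3)3 (5 mol%), toluene/EtOH 1:1, 40 °C
Reagents that add atoms: none
Why: Homogeneous hydrogenation with Wilkinson's catalyst RhCl(PPh3)3 adds H2 across the unhindered 1,2-disubstituted alkene by oxidative addition, migratory insertion and reductive elimination at rhodium and, unlike heterogeneous palladium, does not hydrogenolyse the benzylic C–O bond, so both geometric isomers of 5 should converge on the saturated benzyl ester with no stereocentre created.

Compound list
1 | undec-10-enoic acid | C=CCCCCCCCCC(=O)O | starting material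
2 | benzyl alcohol | OCc1ccccc1 | starting material
3 | benzyl undec-10-enoate | C=CCCCCCCCCC(=O)OCc1ccccc1 | intermediate
4 | undec-1-ene | C=CCCCCCCCCC | starting material
5 | benzyl (E)-icos-10-enoate (major isomer drawn; Z isomer carried along) | CCCCCCCCC/C=C/CCCCCCCCC(=O)OCc1ccccc1 | intermediate
6 | benzyl icosanoate (eicosanoic acid phenylmethyl ester) | CCCCCCCCCCCCCCCCCCCC(=O)OCc1ccccc1 | target

Total step count: 3
Longest linear sequence: 3 steps (1 → 3 → 5 → 6)

Steps most likely to fail

Step 2. Statistical scrambling may leave too much of 3 as its diester homodimer. Ruthenium-hydride-mediated double-bond migration may also shift the chain length, giving homologues that co-elute with the product at every later stage. The fallback sets out from 3 and returns to the route at 6. It builds the same C10=C11 bond by a non-statistical carbonyl olefination. Ozone in CH2Cl2 at −78 °C should convert the terminal alkene of 3 into the secondary ozonide benzyl 9-(1,2,4-trioxolan-3-yl)nonanoate F1. PPh3 reduces this in the same flask to benzyl 10-oxodecanoate F2. Separately, commercial decyltriphenylphosphonium bromide and NaN(SiMe3)2 in THF give decylidene(triphenyl)phosphorane F3. Addition of F2 at −78 °C should give benzyl (Z)-icos-10-enoate F4 by a salt-free Wittig olefination, in which the non-stabilised ylide attacks the aldehyde far faster than the ester. F4 is then hydrogenated with H2 and RhCl(PPh3)3 as in step 3 to reach 6.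

Step 3. Saturation of the internal, mainly trans alkene by the bulky rhodium catalyst may stall before completion, leaving unsaturated ester that cannot be separated from the product. The fallback sets out from 5 and returns at 6. It accepts loss of the benzyl group instead of avoiding it. Hydrogen over Pd/C (palladium on carbon) in EtOAc/EtOH should saturate the alkene and cleave the benzyl ester together, giving icosanoic acid F5. F5 is a crystalline solid that can be recrystallised free of any minor impurities. It is then re-esterified with 2 under the conditions of step 1 (TsOH·H2O, toluene, Dean–Stark) to give 6.

Step 1. The esterification equilibrium may not be driven fully to the ester. Acid-promoted self-condensation of benzyl alcohol may also consume the alcohol and complicate purification. The fallback sets out from 1 and returns at 3. It forms the ester by O-alkylation instead of acyl substitution. K2CO3 in DMF at room temperature deprotonates 1 to potassium undec-10-enoate F6. F6 should displace bromide from benzyl bromide in an SN2 reaction to give 3, with no acid present and no equilibrium to shift.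

Further compounds
F1 | step 2 | benzyl 9-(1,2,4-trioxolan-3-yl)nonanoate | O=C(CCCCCCCCC1OCOO1)OCc1ccccc1
F2 | step 2 | benzyl 10-oxodecanoate | O=CCCCCCCCCC(=O)OCc1ccccc1
F3 | step 2 | decylidene(triphenyl)phosphorane | CCCCCCCCCC=P(c1ccccc1)(c1ccccc1)c1ccccc1
F4 | step 2 | benzyl (Z)-icos-10-enoate | CCCCCCCCC/C=C\CCCCCCCCC(=O)OCc1ccccc1
F5 | step 3 | icosanoic acid | CCCCCCCCCCCCCCCCCCCC(=O)O
F6 | step 1 | potassium undec-10-enoate | C=CCCCCCCCCC(=O)[O-].[K+]
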